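**Plan**
Retrosynthesis cuts, in this order: the pyranone bond C4′–C4a′ (coumarin numbering; hydroarylation of an aryl propiolate), the propiolate ester C–O, the C2–OAc bond and the C3 oxidation level, the decalin bonds C4–C5 and C9–C10 (drimane numbering; epoxy-allylsilane bicyclisation), the allylic C11–OAr ether, and the chain bonds C6–C7 and C8–C12.
Forward: an epoxy allylsilane alcohol carrying all 15 terpene carbons (from geranyl acetate and ethyl acetoacetate) is joined by Mitsunobu etherification to a mono-silylated 2,4-dimethoxyresorcinol; rings A and B then form together in one cation–olefin cascade, ring A is taken to the 2-acetoxy-3-ketone, and the pyranone ring is closed last.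
Stereochemistry: Shi epoxidation fixes an (R)-epoxide that steers the chair–chair cascade (C5, C10); the allylsilane geometry (CH2OAr cis to the chain, from an (E)-enol triflate) sets C9 with its arm axial; C2 comes from enolate hydroxylation anti to the axial methyls followed by SN2 inversion.
Enabling feature: in the pyranone ring (O1′, C2′, C3′, C4′, C4a′, C8a′) the bond C4′–C4a′ lies ortho to the lactone oxygen on C8a′ and para to the ether oxygen on C7′, while the other ortho carbon C8′ bears OMe, so an aryl propiolate has one activated carbon for 6-endo closure. This lactone is the part least tolerant of enolate, hydride and Lewis-acid chemistry, so it is made after all terpene work is done.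

Key step: step 17

Remark: the target is read as (2R,5S,9S,10R) in drimane numbering: trans-decalin, C9–CH2OAr axial and anti to C10–CH3, C2–OAc syn to C10–CH3. The D-fructose-derived Shi ketone is assumed to give the (R)-epoxide, as it does for related 2-methylalk-2-enes, and compounds 1, 5, 10 and 24 are taken as commercial.

**Route**

Step 1
Reactants: 1 3-hydroxy-2,4-dimethoxybenzaldehyde
Product: 3 2,4-dimethoxybenzene-1,3-diol, via aryl formate 2 (not isolated)
Conditions: 30% aq. H2O2, cat. H2SO4, MeOH, rt
Reagents that add atoms: hydrogen peroxide, OO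
Why: Acid-catalysed Dakin oxidation, in which aryl migration in the perhemiacetal is favoured by the ortho and para methoxy groups and the resulting formate is methanolysed in the same pot.

Step 2
Reactants: 3 2,4-dimethoxybenzene-1,3-diol
Product: 4 2,6-dimethoxy-3-[(triisopropylsilyl)oxy]phenol
Conditions: i-Pr3SiCl (1.05 equiv), imidazole, DMF, 0 °C
Reagents that add atoms: chlorotriisopropylsilane, CC(C)[Si](Cl)(C(C)C)C(C)C
Why: Silylation with a bulky silyl chloride should select on steric grounds the hydroxyl with one ortho substituent over the hydroxyl flanked by two methoxy groups, which stays free for the later etherification.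

Step 3
Reactants: 5 geranyl acetate
Product: 6 (2E)-5-[(2R)-3,3-dimethyloxiran-2-yl]-3-methylpent-2-en-1-yl acetate
Conditions: D-fructose-derived Shi ketone (0.3 equiv), Oxone (2KHSO5·KHSO4·K2SO4), K2CO3, Bu4NHSO4, MeCN/CH2(OMe)2/aq. Na2B4O7 buffer (pH about 10.5), 0 °C
Reagents that add atoms: potassium peroxymonosulfate, [K+].[O-]S(=O)(=O)OO
Why: Shi asymmetric epoxidation, in which the dioxirane attacks the electron-rich distal alkene (the 2,3-alkene is deactivated by the allylic acetate) through the spiro transition state and should set the (R) configuration of the epoxide carbon.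

Step 4
Reactants: 6 (R)-6,7-epoxygeranyl acetate
Product: 7 (2E)-5-[(2R)-3,3-dimethyloxiran-2-yl]-3-methylpent-2-en-1-ol
Conditions: K2CO3 (0.2 equiv), MeOH, 0 °C to rt
Reagents that add atoms: none
Why: Base-catalysed transesterification removes the acetate without touching the trisubstituted epoxide.

Step 5
Reactants: 7 (R)-6,7-epoxygeraniol
Product: 9 (2R)-3-[(3E)-5-bromo-3-methylpent-3-en-1-yl]-2,2-dimethyloxirane, via allylic mesylate 8 (not isolated)
Conditions: MsCl, Et3N, THF, –40 °C; then LiBr, THF, 0 °C
Reagents that add atoms: lithium bromide, [Li+].[Br-]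
Why: Mesylation followed by SN2 displacement with bromide at the primary allylic carbon is the standard route to epoxy-prenyl bromides and leaves epoxide and alkene geometry intact.

Step 6
Reactants: 10 ethyl acetoacetate; 9 (R)-6,7-epoxygeranyl bromide
Product: 12 ethyl (6E)-9-[(2R)-3,3-dimethyloxiran-2-yl]-7-methyl-3-oxonon-6-enoate, via acetoacetate dianion 11 (not isolated)
Conditions: NaH, then n-BuLi, THF, 0 °C; add 9, 0 °C; AcOH/H2O quench
Reagents that add atoms: none
Why: γ-Alkylation of the acetoacetate dianion, which reacts at its more basic terminal carbon with the allylic bromide faster than with the epoxide.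

Step 7
Reactants: 12 β-keto ester
Product: 13 ethyl (2E,6E)-9-[(2R)-3,3-dimethyloxiran-2-yl]-7-methyl-3-{[(trifluoromethyl)sulfonyl]oxy}nona-2,6-dienoate
Conditions: aq. Me4NOH, Tf2O, hexanes, 5–10 °C
Reagents that add atoms: trifluoromethanesulfonic anhydride, O=S(=O)(OS(=O)(=O)C(F)(F)F)C(F)(F)F
Why: O-Triflation of the non-chelated tetramethylammonium enolate of a β-keto ester, which reacts from the extended geometry and should give the (E)-enol triflate (OTf trans to CO2Et, chain cis to CO2Et).

Step 8
Reactants: 13 (E)-enol triflate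
Product: 14 ethyl (2E,6E)-9-[(2R)-3,3-dimethyloxiran-2-yl]-7-methyl-3-[(trimethylsilyl)methyl]nona-2,6-dienoate
Conditions: Me3SiCH2MgCl (1.5 equiv), Pd(PPh3)4 (5 mol%), THF, 0 °C to rt
Reagents that add atoms: (trimethylsilyl)methylmagnesium chloride, C[Si](C)(C)C[Mg]Cl
Why: Kumada–Corriu coupling of an enol triflate proceeds with retention of alkene geometry, so the silylmethyl group ends trans to the ester and the chain cis to it, and the catalysed coupling outruns Grignard addition to the hindered enoate or the epoxide.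

Step 9
Reactants: 14 allylsilane ester
Product: 15 (2E,6E)-9-[(2R)-3,3-dimethyloxiran-2-yl]-7-methyl-3-[(trimethylsilyl)methyl]nona-2,6-dien-1-ol
Conditions: i-Bu2AlH (2.2 equiv), CH2Cl2, –78 °C; aq. potassium sodium tartrate
Reagents that add atoms: none
Why: 1,2-Reduction of the conjugated ester by i-Bu2AlH at low temperature gives the allylic alcohol without opening the trisubstituted epoxide or moving the alkene.

Step 10
Reactants: 15 epoxy allylsilane alcohol; 4 mono-silylated phenol
Product: 16 {2,4-dimethoxy-3-[((2E,6E)-9-[(2R)-3,3-dimethyloxiran-2-yl]-7-methyl-3-[(trimethylsilyl)methyl]nona-2,6-dien-1-yl)oxy]phenoxy}triisopropylsilane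
Conditions: PPh3, DIAD, THF, 0 °C to rt
Reagents that add atoms: none
Why: Mitsunobu etherification of a primary allylic alcohol with a phenol forms the C11–OAr bond at an unhindered carbon under neutral conditions that spare epoxide and allylsilane.

Step 11
Reactants: 16 epoxy allylsilane aryl ether
Product: 17 (3R,5S,9S,10R)-11-[2,6-dimethoxy-3-(triisopropylsilyloxy)phenoxy]drim-8(12)-en-3-ol (trans-decalin; 3-OH equatorial and cis to C10–CH3; C9–CH2OAr axial and anti to C10–CH3)
Conditions: MeAlCl2 (2.5 equiv), CH2Cl2, –78 °C; then H2O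
Reagents that add atoms: none
Why: Epoxide-initiated cation–olefin bicyclisation through a chair–chair (Stork–Eschenmoser) array ended by the allylsilane: the (R)-epoxide fixes the face of attack at C4 and leaves the C3 hydroxyl equatorial, anti addition across the (E)-alkene makes the ring fusion trans (C5–H anti to C10–CH3), the allylsilane geometry with CH2OAr cis to the chain places C11 axial on C9, and loss of silicon from the β-silyl cation gives only the exocyclic C8=C12 alkene, MeAlCl2 also acting as proton scavenger.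

Step 12
Reactants: 17 bicyclic alcohol
Product: 18 (5S,9S,10R)-11-[2,6-dimethoxy-3-(triisopropylsilyloxy)phenoxy]drim-8(12)-en-3-one
Conditions: Dess–Martin periodinane, NaHCO3, CH2Cl2, rt
Reagents that add atoms: none
Why: Dess–Martin oxidation converts the hindered secondary alcohol into the ketone under near-neutral conditions that leave the exocyclic alkene, the aryl ethers and the silyl ether untouched.

Step 13
Reactants: 18 ketone
Product: 20 (2S,5S,9S,10R)-2-hydroxy-11-[2,6-dimethoxy-3-(triisopropylsilyloxy)phenoxy]drim-8(12)-en-3-one (2-OH anti to C10–CH3), via potassium enolate 19 (not isolated)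
Conditions: KN(SiMe3)2, THF, –78 °C; then trans-2-(phenylsulfonyl)-3-phenyloxaziridine, –78 °C; AcOH quench
Reagents that add atoms: trans-2-(phenylsulfonyl)-3-phenyloxaziridine, O=S(=O)(N1OC1c1ccccc1)c1ccccc1
Why: Davis hydroxylation of the only possible enolate (C4 is quaternary), in which the oxaziridine should approach C2 on the face away from the syn-axial methyls on C4 and C10 to give the 2-hydroxyl anti to C10–CH3, an oxidant that does not attack the exocyclic alkene.

Step 14
Reactants: 20 ketol
Product: 22 (2R,5S,9S,10R)-2-acetoxy-11-[2,6-dimethoxy-3-(triisopropylsilyloxy)phenoxy]drim-8(12)-en-3-one (2-OAc syn to C10–CH3), via keto triflate 21 (not isolated)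
Conditions: Tf2O, 2,6-lutidine, CH2Cl2, –78 °C; then Bu4NOAc, MeCN, –40 to 0 °C
Reagents that add atoms: tetrabutylammonium acetate, CCCC[N+](CCCC)(CCCC)CCCC.CC(=O)[O-]
Why: SN2 displacement of a carbonyl-activated α-keto triflate by acetate proceeds with inversion, turning the equatorial (2S) oxygen into the (2R) acetate syn to C10–CH3 that the target requires, the equatorial triflate having no antiperiplanar C1–H for elimination.

Step 15
Reactants: 22 silyl-protected acetoxy ketone
Product: 23 (2R,5S,9S,10R)-2-acetoxy-11-(3-hydroxy-2,6-dimethoxyphenoxy)drim-8(12)-en-3-one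
Conditions: Bu4NF/AcOH (1:1), THF, 0 °C
Reagents that add atoms: none
Why: Fluoride cleavage of the aryl silyl ether, buffered with acetic acid so that the phenoxide is protonated at once and the epimerisable α-acetoxy ketone is not exposed to base.

Step 16
Reactants: 23 phenol; 24 propiolic acid
Product: 25 3-{[(2R,5S,9S,10R)-2-acetoxy-3-oxodrim-8(12)-en-11-yl]oxy}-2,4-dimethoxyphenyl propiolate
Conditions: DCC, DMAP (5 mol%), CH2Cl2, –20 to 0 °C
Reagents that add atoms: none
Why: Steglich esterification at low temperature with only catalytic DMAP acylates the phenol while limiting conjugate addition to the propiolate and epimerisation at C2.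

Step 17
Reactants: 25 aryl propiolate
Product: 26 CNP0183157.1, (2R,5S,9S,10R)-2-acetoxy-11-[(6,8-dimethoxy-2-oxo-2H-chromen-7-yl)oxy]drim-8(12)-en-3-one
Conditions: [(t-Bu)2(2-biphenylyl)P]Au(NCMe)SbF6 (5 mol%), CH2Cl2, rt
Reagents that add atoms: none
Why: The cationic monovalent gold complex binds the terminal alkyne, the arene carbon ortho to the ester oxygen adds to the alkyne terminus in a Friedel–Crafts sense to give a vinyl-gold Wheland intermediate, and rearomatisation with protodeauration releases the 2H-chromen-2-one. The closest known reaction type is the gold- or platinum-catalysed intramolecular hydroarylation of aryl propiolates to coumarins. The pyranone ring closes in 6-endo-dig mode, forming C4′–C4a′. No stereocentre is created, and C2, C5, C9 and C10 are not exposed to base or hydride. The step needs attack at C4a′ and not at the ipso or the other ortho carbon, and no activation of the C8=C12 alkene: C8′ is blocked by its methoxy group, C4a′ is para to the C7′ ether oxygen, an ipso adduct could only reach the same coumarin by 1,2-vinyl shift, and the soft carbophilic catalyst prefers the alkyne to a 1,1-disubstituted alkene, a preformed silver-free complex being chosen to avoid acid that could move the exocyclic alkene.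

**Compound list**

1 | 3-hydroxy-2,4-dimethoxybenzaldehyde | O=Cc1ccc(OC)c(O)c1OC | starting material
2 | 3-hydroxy-2,4-dimethoxyphenyl formate | O=COc1ccc(OC)c(O)c1OC | intermediate
3 | 2,4-dimethoxybenzene-1,3-diol | Oc1ccc(OC)c(O)c1OC | intermediate
4 | 2,6-dimethoxy-3-[(triisopropylsilyl)oxy]phenol | CC(C)[Si](Oc1ccc(OC)c(O)c1OC)(C(C)C)C(C)C | intermediate
5 | geranyl acetate | CC(C)=CCC/C(C)=C/COC(C)=O | starting material
6 | (2E)-5-[(2R)-3,3-dimethyloxiran-2-yl]-3-methylpent-2-en-1-yl acetate | CC1(C)O[C@@H]1CC/C(C)=C/COC(C)=O | intermediate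
7 | (2E)-5-[(2R)-3,3-dimethyloxiran-2-yl]-3-methylpent-2-en-1-ol | CC1(C)O[C@@H]1CC/C(C)=C/CO | intermediate
8 | (2E)-5-[(2R)-3,3-dimethyloxiran-2-yl]-3-methylpent-2-en-1-yl methanesulfonate | CC1(C)O[C@@H]1CC/C(C)=C/COS(C)(=O)=O | intermediate
9 | (2R)-3-[(3E)-5-bromo-3-methylpent-3-en-1-yl]-2,2-dimethyloxirane | CC1(C)O[C@@H]1CC/C(C)=C/CBr | intermediate
10 | ethyl acetoacetate | CCOC(=O)CC(C)=O | starting material
11 | ethyl acetoacetate dianion (lithium sodium salt) | [Li+].[Na+].[CH2-]C(=O)[CH-]C(=O)OCC | intermediate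
12 | ethyl (6E)-9-[(2R)-3,3-dimethyloxiran-2-yl]-7-methyl-3-oxonon-6-enoate | CC1(C)O[C@@H]1CC/C(C)=C/CCC(=O)CC(=O)OCC | intermediate
13 | ethyl (2E,6E)-9-[(2R)-3,3-dimethyloxiran-2-yl]-7-methyl-3-{[(trifluoromethyl)sulfonyl]oxy}nona-2,6-dienoate | CC1(C)O[C@@H]1CC/C(C)=C/CC/C(OS(=O)(=O)C(F)(F)F)=C\C(=O)OCC | intermediate
14 | ethyl (2E,6E)-9-[(2R)-3,3-dimethyloxiran-2-yl]-7-methyl-3-[(trimethylsilyl)methyl]nona-2,6-dienoate | CC1(C)O[C@@H]1CC/C(C)=C/CC/C(C[Si](C)(C)C)=C\C(=O)OCC | intermediate
15 | (2E,6E)-9-[(2R)-3,3-dimethyloxiran-2-yl]-7-methyl-3-[(trimethylsilyl)methyl]nona-2,6-dien-1-ol | CC1(C)O[C@@H]1CC/C(C)=C/CC/C(C[Si](C)(C)C)=C\CO | intermediate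
16 | aryl ether of 15 with phenol 4 | CC1(C)O[C@@H]1CC/C(C)=C/CC/C(C[Si](C)(C)C)=C\COc1c(OC)ccc(O[Si](C(C)C)(C(C)C)C(C)C)c1OC | intermediate
17 | (3R,5S,9S,10R)-11-[2,6-dimethoxy-3-(triisopropylsilyloxy)phenoxy]drim-8(12)-en-3-ol | C=C1CC[C@@H]2C(C)(C)[C@H](O)CC[C@@]2(C)[C@H]1COc1c(OC)ccc(O[Si](C(C)C)(C(C)C)C(C)C)c1OC | intermediate
18 | (5S,9S,10R)-11-[2,6-dimethoxy-3-(triisopropylsilyloxy)phenoxy]drim-8(12)-en-3-one | C=C1CC[C@@H]2C(C)(C)C(=O)CC[C@@]2(C)[C@H]1COc1c(OC)ccc(O[Si](C(C)C)(C(C)C)C(C)C)c1OC | intermediate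
19 | potassium 2-en-3-olate of 18 | C=C1CC[C@@H]2C(C)(C)C([O-])=CC[C@@]2(C)[C@H]1COc1c(OC)ccc(O[Si](C(C)C)(C(C)C)C(C)C)c1OC.[K+] | intermediate
20 | (2S,5S,9S,10R)-2-hydroxy-11-[2,6-dimethoxy-3-(triisopropylsilyloxy)phenoxy]drim-8(12)-en-3-one | C=C1CC[C@@H]2C(C)(C)C(=O)[C@@H](O)C[C@@]2(C)[C@H]1COc1c(OC)ccc(O[Si](C(C)C)(C(C)C)C(C)C)c1OC | intermediate
21 | 2-O-trifluoromethanesulfonate of 20 | C=C1CC[C@@H]2C(C)(C)C(=O)[C@@H](OS(=O)(=O)C(F)(F)F)C[C@@]2(C)[C@H]1COc1c(OC)ccc(O[Si](C(C)C)(C(C)C)C(C)C)c1OC | intermediate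
22 | (2R,5S,9S,10R)-2-acetoxy-11-[2,6-dimethoxy-3-(triisopropylsilyloxy)phenoxy]drim-8(12)-en-3-one | C=C1CC[C@@H]2C(C)(C)C(=O)[C@H](OC(C)=O)C[C@@]2(C)[C@H]1COc1c(OC)ccc(O[Si](C(C)C)(C(C)C)C(C)C)c1OC | intermediate
23 | (2R,5S,9S,10R)-2-acetoxy-11-(3-hydroxy-2,6-dimethoxyphenoxy)drim-8(12)-en-3-one | C=C1CC[C@@H]2C(C)(C)C(=O)[C@H](OC(C)=O)C[C@@]2(C)[C@H]1COc1c(OC)ccc(O)c1OC | intermediate
24 | propiolic acid | C#CC(=O)O | starting material
25 | 3-{[(2R,5S,9S,10R)-2-acetoxy-3-oxodrim-8(12)-en-11-yl]oxy}-2,4-dimethoxyphenyl propiolate | C=C1CC[C@@H]2C(C)(C)C(=O)[C@H](OC(C)=O)C[C@@]2(C)[C@H]1COc1c(OC)ccc(OC(=O)C#C)c1OC | intermediate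
26 | CNP0183157.1, (2R,5S,9S,10R)-2-acetoxy-11-[(6,8-dimethoxy-2-oxo-2H-chromen-7-yl)oxy]drim-8(12)-en-3-one | C=C1CC[C@@H]2C(C)(C)C(=O)[C@H](OC(C)=O)C[C@@]2(C)[C@H]1COc1c(OC)cc2ccc(=O)oc2c1OC | target

**Step count**
Total: 17 steps. Longest linear sequence: 15 steps (steps 3–17, from geranyl acetate); the aryl fragment (steps 1–2) joins at step 10.

**Steps most likely to fail, with fallbacks**

Step 11. The Lewis acid may ionise the allylic aryl ether instead of the epoxide. The resulting allyl cation is stabilised by the β-silicon and would collapse to a diene with loss of silicon. The electron-rich arene may also intercept a cationic intermediate. The fallback runs the cascade as a radical process without Lewis acid and without silicon. It sets out from enol triflate 13. Coupling with MeMgBr under Fe(acac)3 catalysis (THF/NMP, –30 °C) should give ethyl (2Z,6E)-9-[(2R)-3,3-dimethyloxiran-2-yl]-3,7-dimethylnona-2,6-dienoate F1 with retention of geometry. Reduction with i-Bu2AlH would give (2Z,6E)-9-[(2R)-3,3-dimethyloxiran-2-yl]-3,7-dimethylnona-2,6-dien-1-ol F2. Mitsunobu coupling with 4 would give the (2Z,6E)-epoxyfarnesyl aryl ether F3. Cp2TiCl (trivalent titanium, from Cp2TiCl2 and Mn dust, THF, rt) would then open the epoxide homolytically at the tertiary carbon. Two 6-endo radical closures through the same chair–chair array should follow, and the tertiary C8 radical is trapped by a second Cp2TiCl and loses a β-hydrogen to give the exocyclic alkene. The fallback rejoins the route at 17.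

Step 14. Backside approach of acetate to C2 runs between the syn-axial methyls on C4 and C10, so enolisation of the keto triflate, attack at sulfur or epimerisation may outrun substitution. The fallback sets C2 by kinetic protonation instead of substitution. It sets out from ketol 20. Acetylation (Ac2O, DMAP, pyridine) would give the equatorial (2S)-2-acetoxy ketone F4. Soft enolisation (Me3SiOTf, Et3N, CH2Cl2, 0 °C) would give the 2-acetoxy-3-(trimethylsilyloxy)-2-ene F5. Protodesilylation with Et3N·3HF at –40 °C should deliver the proton to C2 on the face remote from the axial methyls, which leaves the acetate syn to C10–CH3. The fallback rejoins the route at 22.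

Step 17. Traces of acid from the cationic catalyst may move the C8=C12 alkene into the ring. Arene attack may also be slow, because the C7′ ether oxygen is twisted out of conjugation by its two methoxy neighbours and donates poorly to C4a′. The fallback closes the pyranone by cross-coupling and lactonisation. It sets out from phenol 23. Iodination with N-iodosuccinimide (MeCN, 0 °C) ortho to the hydroxyl and para to the terpenyl ether would give the 4-iodo-3-hydroxy-2,6-dimethoxyphenyl ether F6. Stille coupling with ethyl (Z)-3-(tributylstannyl)acrylate (Pd2(dba)3, AsPh3, CuI, DMF, rt to 50 °C) would give the (Z)-2-hydroxycinnamate F7. This ester should lactonise in the flask with loss of ethanol and arrive at 26.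

**Further compounds**

F1 | step 11 | ethyl (2Z,6E)-9-[(2R)-3,3-dimethyloxiran-2-yl]-3,7-dimethylnona-2,6-dienoate | CC1(C)O[C@@H]1CC/C(C)=C/CC/C(C)=C\C(=O)OCC
F2 | step 11 | (2Z,6E)-9-[(2R)-3,3-dimethyloxiran-2-yl]-3,7-dimethylnona-2,6-dien-1-ol | CC1(C)O[C@@H]1CC/C(C)=C/CC/C(C)=C\CO
F3 | step 11 | aryl ether of F2 with phenol 4 | CC1(C)O[C@@H]1CC/C(C)=C/CC/C(C)=C\COc1c(OC)ccc(O[Si](C(C)C)(C(C)C)C(C)C)c1OC
F4 | step 14 | (2S,5S,9S,10R)-2-acetoxy-11-[2,6-dimethoxy-3-(triisopropylsilyloxy)phenoxy]drim-8(12)-en-3-one | C=C1CC[C@@H]2C(C)(C)C(=O)[C@@H](OC(C)=O)C[C@@]2(C)[C@H]1COc1c(OC)ccc(O[Si](C(C)C)(C(C)C)C(C)C)c1OC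
F5 | step 14 | (5S,9S,10R)-2-acetoxy-3-(trimethylsilyloxy)-11-[2,6-dimethoxy-3-(triisopropylsilyloxy)phenoxy]drima-2,8(12)-diene | C=C1CC[C@@H]2C(C)(C)C(O[Si](C)(C)C)=C(OC(C)=O)C[C@@]2(C)[C@H]1COc1c(OC)ccc(O[Si](C(C)C)(C(C)C)C(C)C)c1OC
F6 | step 17 | (2R,5S,9S,10R)-2-acetoxy-11-(3-hydroxy-4-iodo-2,6-dimethoxyphenoxy)drim-8(12)-en-3-one | C=C1CC[C@@H]2C(C)(C)C(=O)[C@H](OC(C)=O)C[C@@]2(C)[C@H]1COc1c(OC)cc(I)c(O)c1OC
F7 | step 17 | ethyl (Z)-3-(4-{[(2R,5S,9S,10R)-2-acetoxy-3-oxodrim-8(12)-en-11-yl]oxy}-2-hydroxy-3,5-dimethoxyphenyl)acrylate | C=C1CC[C@@H]2C(C)(C)C(=O)[C@H](OC(C)=O)C[C@@]2(C)[C@H]1COc1c(OC)cc(/C=C\C(=O)OCC)c(O)c1OC
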